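**Retrosynthetic overview**
1. Target ⇐ its bis-pivalate (ester hydrolysis only).
2. C3 stereocentre ⇐ racemic 2-methoxy acetal of the isoflavan: chiral-acid-controlled reductive removal of the acetal oxygen through the achiral 3-aryl-4H-chromene (protonation at C3, then hydride at C2).
3. Rings C and D ⇐ one thermal operation: an o-quinone methide from a ring A salicyl alcohol adds to a ring B β-methoxystyrene (hetero-Diels–Alder, ring C) while the aryl 1,1-dimethylpropargyl ether on ring B undergoes Claisen/1,5-H shift/oxa-6π closure (ring D).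
4. Ring B partner ⇐ 2,4-dihydroxybenzaldehyde (pivaloylation, O-propargylation, Wittig); ring A partner ⇐ 2,4-dihydroxy-6-methoxybenzaldehyde (pivaloylation, NaBH4).
5. Ring order: A and B are bought as the two aldehydes; C and D close together in step 6; no ring is formed afterwards.

Assumption: 2,4-dihydroxy-6-methoxybenzaldehyde is taken as a catalogue compound; the given SMILES reads as the (3R) enantiomer; ring A = methoxy-bearing benzene ring, C = its dihydropyran, B = second benzene ring, D = its dimethylpyran.

**Step 1**
Reactants: 1 2,4-dihydroxybenzaldehyde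
Product: 2 4-formyl-3-hydroxyphenyl pivalate
Conditions: PivCl (1.05 equiv), Et3N, CH2Cl2, −20 to 0 °C
Reagents that add atoms: pivaloyl chloride, CC(C)(C)C(Cl)=O
Why: Phenol acylation in which the 2-OH is locked in a hydrogen bond to the formyl group, so the more nucleophilic 4-OH is esterified selectively; no stereocentre.

**Step 2**
Reactants: 2 4-formyl-3-hydroxyphenyl pivalate; 3 3-chloro-3-methylbut-1-yne
Product: 4 4-formyl-3-[(2-methylbut-3-yn-2-yl)oxy]phenyl pivalate
Conditions: DBU (1.3 equiv), CuCl2 (1 mol %), MeCN, 0 °C to rt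
Reagents that add atoms: none
Why: Copper-catalysed O-propargylation of a phenol with a tertiary propargyl chloride is the standard entry to aryl 1,1-dimethylpropargyl ethers and works best with acidic phenols such as this ortho-formyl phenol, while the hindered pivalate tolerates DBU.

**Step 3**
Reactants: 4 4-formyl-3-[(2-methylbut-3-yn-2-yl)oxy]phenyl pivalate
Product: 5 4-(2-methoxyethenyl)-3-[(2-methylbut-3-yn-2-yl)oxy]phenyl pivalate (E/Z mixture)
Conditions: MeOCH2PPh3Cl (1.3 equiv), KN(SiMe3)2 (1.25 equiv), THF, −78 to 0 °C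
Reagents that add atoms: (methoxymethyl)triphenylphosphonium chloride, COC[P+](c1ccccc1)(c1ccccc1)c1ccccc1.[Cl-]
Why: Wittig methoxymethylenation gives the β-methoxystyrene as an E/Z mixture, which is acceptable because C3 is only fixed in step 7; the aldehyde outcompetes the hindered pivalate for the ylide, and the base is fully consumed by the salt so the terminal alkyne is not deprotonated.

**Step 4**
Reactants: 6 2,4-dihydroxy-6-methoxybenzaldehyde
Product: 7 4-formyl-3-hydroxy-5-methoxyphenyl pivalate
Conditions: PivCl (1.05 equiv), Et3N, CH2Cl2, −20 to 0 °C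
Reagents that add atoms: pivaloyl chloride, CC(C)(C)C(Cl)=O
Why: Same selective phenol acylation as in step 1, the hydrogen-bonded 2-OH staying free for the later ring C closure; no stereocentre.

**Step 5**
Reactants: 7 4-formyl-3-hydroxy-5-methoxyphenyl pivalate
Product: 8 3-hydroxy-4-(hydroxymethyl)-5-methoxyphenyl pivalate
Conditions: NaBH4, THF/MeOH, 0 °C; pH 7 buffer work-up, used crude
Reagents that add atoms: none
Why: Borohydride reduction of the aldehyde to the salicyl alcohol leaves the aryl pivalate untouched at 0 °C; 8 is acid-labile and is carried on directly.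

**Step 6**
Reactants: 8 3-hydroxy-4-(hydroxymethyl)-5-methoxyphenyl pivalate; 5 4-(2-methoxyethenyl)-3-[(2-methylbut-3-yn-2-yl)oxy]phenyl pivalate
Product: 12 rac-3-[2,2-dimethyl-5-(pivaloyloxy)-2H-chromen-8-yl]-2,5-dimethoxychroman-7-yl pivalate (cis/trans mixture), via o-quinone methide 9 (not isolated), via chromene enol ether 10 (not isolated), via propargyl cycloadduct 11 (not isolated)
Conditions: o-xylene (0.05 M), 4 Å MS, 145 °C, 8 (2 equiv) added over 6 h, then 12 h
Reagents that add atoms: none
Why: Proposed new method: two thermal pericyclic sequences are merged in one pot, namely loss of water from the electron-rich salicyl alcohol to o-quinone methide 9, which adds to the enol ether in an inverse-electron-demand hetero-Diels–Alder reaction with the nucleophilic aryl-bearing carbon bonding to the methide CH2 (ring C, 2-methoxy-3-aryl regiochemistry), and aromatic propargyl Claisen rearrangement of the aryl ether to its only free ortho position followed by 1,5-H shift and oxa-6π electrocyclisation (ring D); the order is immaterial since 10 and 11 converge on 12, the C2/C3 centres formed are racemic and are reset in step 7, and the closest known reaction types are the thermal o-quinone methide/enol ether cycloaddition to 2-alkoxychromans and the thermal conversion of aryl 1,1-dimethylpropargyl ethers into 2,2-dimethylchromenes.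

**Step 7**
Reactants: 12 rac-3-[2,2-dimethyl-5-(pivaloyloxy)-2H-chromen-8-yl]-2,5-dimethoxychroman-7-yl pivalate
Product: 14 (3R)-3-[2,2-dimethyl-5-(pivaloyloxy)-2H-chromen-8-yl]-5-methoxychroman-7-yl pivalate, via 4H-chromene 13 (not isolated)
Conditions: 3,3'-bis(2,4,6-triisopropylphenyl)-BINOL N-triflylphosphoramide (10 mol %, the one enantiomer that delivers 3R), 5 Å MS, PhMe, 60 °C, 2 h; then Hantzsch ester (1.5 equiv), −10 °C
Reagents that add atoms: none
Why: Proposed new method: the strong chiral Brønsted acid ionises the acetal (loss of MeOH) to a chroman-2-ylium/phosphoramidate ion pair that sheds H-3 to the conjugated enol ether 13, so all stereoisomers of 12 funnel into one achiral intermediate; re-protonation of 13 at C3 inside the chiral ion pair sets the C3 stereocentre (R) and the oxocarbenium ion is trapped at C2 by hydride from the Hantzsch ester before it can re-epimerise, while the much less basic ring D alkene and the pivalates stay untouched; the closest known reaction types are chiral-acid/Hantzsch-ester transfer hydrogenation of 3-substituted quinolines (enantioselective enamine protonation, then hydride) and of benzopyrylium ions and the enantioselective protonation of enol ethers by N-triflylphosphoramides, and which catalyst antipode gives 3R must be settled on the first run.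

**Step 8**
Reactants: 14 (3R)-3-[2,2-dimethyl-5-(pivaloyloxy)-2H-chromen-8-yl]-5-methoxychroman-7-yl pivalate
Product: 15 (3R)-3-(5-hydroxy-2,2-dimethyl-2H-chromen-8-yl)-5-methoxychroman-7-ol
Conditions: LiOH, THF/H2O (degassed), rt to 40 °C; then 1 M HCl
Reagents that add atoms: none
Why: Saponification of the two aryl pivalates; C3 carries no acidifying group so the stereocentre is not at risk, and air is excluded because the phenoxides are electron-rich.

**Compound list**
1 | 2,4-dihydroxybenzaldehyde | O=Cc1ccc(O)cc1O | starting material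
2 | 4-formyl-3-hydroxyphenyl pivalate | CC(C)(C)C(=O)Oc1ccc(C=O)c(O)c1 | intermediate
3 | 3-chloro-3-methylbut-1-yne | C#CC(C)(C)Cl | starting material
4 | 4-formyl-3-[(2-methylbut-3-yn-2-yl)oxy]phenyl pivalate | CC(C)(C)C(=O)Oc1ccc(C=O)c(OC(C)(C)C#C)c1 | intermediate
5 | 4-(2-methoxyethenyl)-3-[(2-methylbut-3-yn-2-yl)oxy]phenyl pivalate (E/Z mixture) | COC=Cc1ccc(OC(=O)C(C)(C)C)cc1OC(C)(C)C#C | intermediate
6 | 2,4-dihydroxy-6-methoxybenzaldehyde | COc1cc(O)cc(O)c1C=O | starting material
7 | 4-formyl-3-hydroxy-5-methoxyphenyl pivalate | COc1cc(OC(=O)C(C)(C)C)cc(O)c1C=O | intermediate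
8 | 3-hydroxy-4-(hydroxymethyl)-5-methoxyphenyl pivalate | COc1cc(OC(=O)C(C)(C)C)cc(O)c1CO | intermediate
9 | 5-methoxy-6-methylidene-3-(pivaloyloxy)cyclohexa-2,4-dien-1-one (o-quinone methide) | C=C1C(=O)C=C(OC(=O)C(C)(C)C)C=C1OC | intermediate
10 | 8-(2-methoxyethenyl)-2,2-dimethyl-2H-chromen-5-yl pivalate (E/Z mixture) | COC=Cc1ccc(OC(=O)C(C)(C)C)c2c1OC(C)(C)C=C2 | intermediate
11 | rac-2,5-dimethoxy-3-{2-[(2-methylbut-3-yn-2-yl)oxy]-4-(pivaloyloxy)phenyl}chroman-7-yl pivalate (cis/trans mixture) | COC1Oc2cc(OC(=O)C(C)(C)C)cc(OC)c2CC1c1ccc(OC(=O)C(C)(C)C)cc1OC(C)(C)C#C | intermediate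
12 | rac-3-[2,2-dimethyl-5-(pivaloyloxy)-2H-chromen-8-yl]-2,5-dimethoxychroman-7-yl pivalate (cis/trans mixture) | COC1Oc2cc(OC(=O)C(C)(C)C)cc(OC)c2CC1c1ccc(OC(=O)C(C)(C)C)c2c1OC(C)(C)C=C2 | intermediate
13 | 3-[2,2-dimethyl-5-(pivaloyloxy)-2H-chromen-8-yl]-5-methoxy-4H-chromen-7-yl pivalate | COc1cc(OC(=O)C(C)(C)C)cc2c1CC(c1ccc(OC(=O)C(C)(C)C)c3c1OC(C)(C)C=C3)=CO2 | intermediate
14 | (3R)-3-[2,2-dimethyl-5-(pivaloyloxy)-2H-chromen-8-yl]-5-methoxychroman-7-yl pivalate | COc1cc(OC(=O)C(C)(C)C)cc2c1C[C@H](c1ccc(OC(=O)C(C)(C)C)c3c1OC(C)(C)C=C3)CO2 | intermediate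
15 | (3R)-3-(5-hydroxy-2,2-dimethyl-2H-chromen-8-yl)-5-methoxychroman-7-ol | COc1cc(O)cc2c1C[C@H](c1ccc(O)c3c1OC(C)(C)C=C3)CO2 | target

**Step count and risks**
Total step count: 8. Longest linear sequence: 6 (1 → 2 → 4 → 5 → 12 → 14 → 15; steps 1, 2, 3, 6, 7, 8).

Most likely to fail, first: step 7 (untested enantioselective reset; possible low ee, dimerisation of 13 or acid damage to ring D). The fallback sets out from 12 and comes back at 14. It abandons asymmetric catalysis for resolution: plain ionic hydrogenation of 12 (Et3SiH, BF3·OEt2, CH2Cl2, −78 °C) gives the racemic bis-pivalate F3, whose enantiomers are separated by preparative chiral SFC on an amylose carbamate phase. The (R)-enantiomer is 14 and goes into step 8; half of the material is lost.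

Second: step 6 (the o-quinone methide may oligomerise faster than it adds to a 1,2-disubstituted enol ether). The fallback sets out from 5 and 7 and comes back at 14, replacing the cycloaddition by a condensation. Compound 5 is heated alone (o-xylene, 145 °C) so that only the Claisen cascade runs and chromene enol ether 10 is isolated. Compound 10 and salicylaldehyde 7 are condensed with HBF4·OEt2 in Et2O/AcOH at 0 °C (aldol-type addition, cyclodehydration) to the isoflavylium tetrafluoroborate F1. MeOH/2,6-lutidine adds methoxide at C2 to give the neutral 2-methoxy-2H-chromene F2. Under the step 7 catalyst with 2.2 equiv of Hantzsch ester, F2 is ionised to the chiral pyrylium ion pair, reduced to 13 and carried on in the same flask to 14. Steps 5 and 6 are then not needed.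

Third: step 5 (8 is an electron-rich salicyl alcohol that can ionise and self-condense on isolation). The fallback sets out from 7 and comes back at 9 inside step 6, using a bench-stable o-quinone methide precursor. After the NaBH4 reduction of 7, TolSO2Na and HCO2H/H2O are added to the same flask, and the benzylic cation is captured as the crystalline sulfone 3-hydroxy-5-methoxy-4-(tosylmethyl)phenyl pivalate F4. In step 6, F4 replaces 8 with Cs2CO3 added; base-induced loss of sulfinate releases 9 in the hot solution of 5.

**Further compounds**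
F1 | step 6 | 3-[2,2-dimethyl-5-(pivaloyloxy)-2H-chromen-8-yl]-5-methoxy-7-(pivaloyloxy)chromenylium tetrafluoroborate | COc1cc(OC(=O)C(C)(C)C)cc2[o+]cc(-c3ccc(OC(=O)C(C)(C)C)c4c3OC(C)(C)C=C4)cc12.F[B-](F)(F)F
F2 | step 6 | rac-3-[2,2-dimethyl-5-(pivaloyloxy)-2H-chromen-8-yl]-2,5-dimethoxy-2H-chromen-7-yl pivalate | COC1Oc2cc(OC(=O)C(C)(C)C)cc(OC)c2C=C1c1ccc(OC(=O)C(C)(C)C)c2c1OC(C)(C)C=C2
F3 | step 7 | rac-3-[2,2-dimethyl-5-(pivaloyloxy)-2H-chromen-8-yl]-5-methoxychroman-7-yl pivalate | COc1cc(OC(=O)C(C)(C)C)cc2c1CC(c1ccc(OC(=O)C(C)(C)C)c3c1OC(C)(C)C=C3)CO2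
F4 | step 5 | 3-hydroxy-5-methoxy-4-[(4-methylphenyl)sulfonylmethyl]phenyl pivalate | COc1cc(OC(=O)C(C)(C)C)cc(O)c1CS(=O)(=O)c1ccc(C)cc1
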